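**Strategy.** The cyclohexene (C1 bears CH2OBz, C2 is the vinylic CH, C3 to C6 are the four cis oxygenated carbons) is cut at C1=C2 and C3–C4. C2–C3 is read as a glycolaldehyde unit. In one pot its enamine adds to the aldehyde carbon (future C4) of an acyclic 2-benzoyloxy-3-silyloxy-5,5-diethoxypentanal (D-proline anti-aldol, setting C3 and C4); its carbonyl carbon C2 then condenses with the unmasked CH2–CHO terminus to close the ring as a 1-formylcyclohexene. The step exploits the C1(=C2H)–C3H(OH)–C4H(OH) enal/anti-diol retron and the all-cis C3–C4–C5 triad, the matched catalyst/Felkin outcome. C5 and C6 come from an iridium-catalysed anti-(benzoyloxy)allylation that installs the C5 benzoate directly.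

Key step: step 5

Assumption: the iridium catalyst carrying (S)-SEGPHOS is taken to give the (3S,4R) enantiomer of 4, by analogy with the facial sense of the parent allyl acetate couplings; if the opposite sense applies, (R)-SEGPHOS is used and nothing else changes.

Step 1
Reactants: 1 acrolein
Product: 2 prop-2-ene-1,1-diyl dibenzoate
Conditions: Bz2O, H2SO4 (cat.), 0 to 23 °C
Reagents that add atoms: benzoic anhydride, O=C(OC(=O)c1ccccc1)c1ccccc1
Why: Acid-catalysed acylal formation is a 1,2-addition of the anhydride across the aldehyde C=O and should leave the vinyl group untouched at low temperature.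

Step 2
Reactants: 2 prop-2-ene-1,1-diyl dibenzoate; 3 3,3-diethoxypropan-1-ol
Product: 4 (3S,4R)-6,6-diethoxy-4-hydroxyhex-1-en-3-yl benzoate
Conditions: [Ir(cod)Cl]2 (2.5 mol%), (S)-SEGPHOS (5 mol%), 4-cyano-3-nitrobenzoic acid (10 mol%), K3PO4 (1 equiv), THF, 90 °C
Reagents that add atoms: none
Why: In this iridium-catalysed transfer-hydrogenative carbonyl (benzoyloxy)allylation from the alcohol oxidation level, the alcohol is dehydrogenated to the aldehyde, which is trapped by the (E)-(benzoyloxy)allyl iridium species through a closed chair transition state, so the anti relation follows from the allyl geometry, the absolute sense from the SEGPHOS-bound cyclometallated catalyst, and one benzoate stays on the allylic oxygen (future C5).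

Step 3
Reactants: 4 (3S,4R)-6,6-diethoxy-4-hydroxyhex-1-en-3-yl benzoate
Product: 5 (3S,4R)-4-[(tert-butyldimethylsilyl)oxy]-6,6-diethoxyhex-1-en-3-yl benzoate
Conditions: TBSOTf, 2,6-lutidine, CH2Cl2, −78 °C
Reagents that add atoms: tert-butyldimethylsilyl triflate, CC(C)(C)[Si](C)(C)OS(=O)(=O)C(F)(F)F
Why: O-Silylation with the silyl triflate at −78 °C should be faster than 1,2-benzoyl migration or activation of the acyclic acetal, and no stereocenter is touched.

Step 4
Reactants: 5 (3S,4R)-4-[(tert-butyldimethylsilyl)oxy]-6,6-diethoxyhex-1-en-3-yl benzoate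
Product: 6 (2R,3R)-3-[(tert-butyldimethylsilyl)oxy]-5,5-diethoxy-1-oxopentan-2-yl benzoate
Conditions: O3, CH2Cl2, −78 °C; then PPh3
Reagents that add atoms: ozone, [O-][O+]=O
Why: Ozonolysis with reductive work-up cleaves the only C=C bond to the aldehyde under neutral conditions that should not enolise the α-benzoyloxy stereocenter; 6 is used crude.

Step 5
Reactants: 6 (2R,3R)-3-[(tert-butyldimethylsilyl)oxy]-5,5-diethoxy-1-oxopentan-2-yl benzoate; 7 2-[(tert-butyldimethylsilyl)oxy]acetaldehyde
Product: 10 (3S,4R,5S,6R)-5-(benzoyloxy)-3,6-bis[(tert-butyldimethylsilyl)oxy]-4-hydroxycyclohex-1-ene-1-carbaldehyde, via heptanal aldol adduct 8 (not isolated), via heptanedial 9 (not isolated)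
Conditions: D-proline (20 mol%), DMF, 4 °C, slow addition of 7 (2 equiv); then TFA, H2O, 0 °C; then Bn2NH, 40 °C
Reagents that add atoms: water, O
Why: D-Proline converts 7 into an (E)-enamine that adds to the free aldehyde of 6 through the hydrogen-bonded chair (Zimmerman–Traxler-type) transition state to give 8, the closest known reaction type being the proline-catalysed direct cross-aldol between α-oxyaldehydes; aqueous TFA then unmasks the diethyl acetal to 9, and dibenzylammonium trifluoroacetate turns the unbranched CH2–CHO terminus into an enamine that attacks the α-silyloxy aldehyde and dehydrates by E1cB to the conjugated enal 10, the known intramolecular aldol condensation of a 1,7-dialdehyde to a cyclohexene-1-carbaldehyde. The six-membered ring closes in the 6-(enolexo)-exo-trig mode. The two new stereocenters (ring C3 and C4) are set anti to each other and in the absolute sense by the carboxylic acid-directed D-proline transition state, and the C4/C5 anti relation is reinforced by the polar Felkin–Anh preference of the (R)-α-benzoyloxy aldehyde, so catalyst and substrate should be matched for the all-cis array. Donor/acceptor selectivity rests on 6 being α-branched (slow enamine formation) and on slow addition of 7, and chemoselectivity on the second aldehyde staying masked as the acetal during the cross-aldol. In the ring closure only the enamine of the unbranched aldehyde can lead to a conjugated enal, the alternative aldol from the α-branched aldehyde being a reversible dead end that cannot dehydrate.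

Step 6
Reactants: 10 (3S,4R,5S,6R)-5-(benzoyloxy)-3,6-bis[(tert-butyldimethylsilyl)oxy]-4-hydroxycyclohex-1-ene-1-carbaldehyde
Product: 11 (3S,4R,5S,6R)-3,6-bis[(tert-butyldimethylsilyl)oxy]-4-hydroxy-1-(hydroxymethyl)cyclohex-1-en-5-yl benzoate
Conditions: NaBH4, CeCl3·7H2O, MeOH, −78 °C
Reagents that add atoms: none
Why: Luche reduction delivers hydride 1,2 to the enal, and the benzoate and silyl ethers should be inert at this temperature.

Step 7
Reactants: 11 (3S,4R,5S,6R)-3,6-bis[(tert-butyldimethylsilyl)oxy]-4-hydroxy-1-(hydroxymethyl)cyclohex-1-en-5-yl benzoate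
Product: 12 [(3S,4R,5S,6R)-5-(benzoyloxy)-3,6-bis[(tert-butyldimethylsilyl)oxy]-4-hydroxycyclohex-1-en-1-yl]methyl benzoate
Conditions: BzCl (1.05 equiv), 2,4,6-collidine, CH2Cl2, −40 to 0 °C
Reagents that add atoms: benzoyl chloride, O=C(Cl)c1ccccc1
Why: In this acyl transfer (esterification) the primary allylic hydroxyl should react far faster than the C4 hydroxyl, which is flanked by a silyl ether and a benzoate.

Step 8
Reactants: 12 [(3S,4R,5S,6R)-5-(benzoyloxy)-3,6-bis[(tert-butyldimethylsilyl)oxy]-4-hydroxycyclohex-1-en-1-yl]methyl benzoate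
Product: 13 [(3S,4S,5R,6R)-5-(benzoyloxy)-3,4,6-trihydroxycyclohex-1-en-1-yl]methyl benzoate
Conditions: HF·pyridine, pyridine, THF, 0 to 23 °C
Reagents that add atoms: none
Why: Fluoride-mediated desilylation under buffered, non-basic conditions should cleave both secondary silyl ethers without base-induced 1,2-benzoyl migration and touches no stereocenter.

**Compound list**

1 | acrolein | C=CC=O | starting material
2 | prop-2-ene-1,1-diyl dibenzoate | C=CC(OC(=O)c1ccccc1)OC(=O)c1ccccc1 | intermediate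
3 | 3,3-diethoxypropan-1-ol | CCOC(CCO)OCC | starting material
4 | (3S,4R)-6,6-diethoxy-4-hydroxyhex-1-en-3-yl benzoate | C=C[C@H](OC(=O)c1ccccc1)[C@H](O)CC(OCC)OCC | intermediate
5 | (3S,4R)-4-[(tert-butyldimethylsilyl)oxy]-6,6-diethoxyhex-1-en-3-yl benzoate | C=C[C@H](OC(=O)c1ccccc1)[C@H](O[Si](C)(C)C(C)(C)C)CC(OCC)OCC | intermediate
6 | (2R,3R)-3-[(tert-butyldimethylsilyl)oxy]-5,5-diethoxy-1-oxopentan-2-yl benzoate | O=C[C@H](OC(=O)c1ccccc1)[C@H](O[Si](C)(C)C(C)(C)C)CC(OCC)OCC | intermediate
7 | 2-[(tert-butyldimethylsilyl)oxy]acetaldehyde | O=CCO[Si](C)(C)C(C)(C)C | starting material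
8 | (2R,3R,4S,5R)-2,5-bis[(tert-butyldimethylsilyl)oxy]-7,7-diethoxy-3-hydroxy-1-oxoheptan-4-yl benzoate | O=C[C@H](O[Si](C)(C)C(C)(C)C)[C@H](O)[C@H](OC(=O)c1ccccc1)[C@H](O[Si](C)(C)C(C)(C)C)CC(OCC)OCC | intermediate
9 | (2R,3R,4S,5R)-2,5-bis[(tert-butyldimethylsilyl)oxy]-3-hydroxy-1,7-dioxoheptan-4-yl benzoate | O=C[C@H](O[Si](C)(C)C(C)(C)C)[C@H](O)[C@H](OC(=O)c1ccccc1)[C@H](O[Si](C)(C)C(C)(C)C)CC=O | intermediate
10 | (3S,4R,5S,6R)-5-(benzoyloxy)-3,6-bis[(tert-butyldimethylsilyl)oxy]-4-hydroxycyclohex-1-ene-1-carbaldehyde | O=CC1=C[C@H](O[Si](C)(C)C(C)(C)C)[C@H](O)[C@H](OC(=O)c2ccccc2)[C@@H]1O[Si](C)(C)C(C)(C)C | intermediate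
11 | (3S,4R,5S,6R)-3,6-bis[(tert-butyldimethylsilyl)oxy]-4-hydroxy-1-(hydroxymethyl)cyclohex-1-en-5-yl benzoate | OCC1=C[C@H](O[Si](C)(C)C(C)(C)C)[C@H](O)[C@H](OC(=O)c2ccccc2)[C@@H]1O[Si](C)(C)C(C)(C)C | intermediate
12 | [(3S,4R,5S,6R)-5-(benzoyloxy)-3,6-bis[(tert-butyldimethylsilyl)oxy]-4-hydroxycyclohex-1-en-1-yl]methyl benzoate | O=C(OCC1=C[C@H](O[Si](C)(C)C(C)(C)C)[C@H](O)[C@H](OC(=O)c2ccccc2)[C@@H]1O[Si](C)(C)C(C)(C)C)c1ccccc1 | intermediate
13 | [(3S,4S,5R,6R)-5-(benzoyloxy)-3,4,6-trihydroxycyclohex-1-en-1-yl]methyl benzoate | O=C(OCC1=C[C@H](O)[C@H](O)[C@H](OC(=O)c2ccccc2)[C@@H]1O)c1ccccc1 | target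

Total step count: 8. Longest linear sequence: 8 steps (1 to 13).

**Steps most likely to fail**

1. Step 5 (key step). What may go wrong: homo-aldol of the donor outrunning the cross-aldol; low facial selectivity; benzoate migration onto the new hydroxyl; β-elimination of silanol or epimerisation next to the aldehyde during the acid/amine stage. The fallback sets out from 6 and returns to the route only at the target 13. It replaces the aldol by olefination and osmylation. A Wittig reaction of 6 with the ylide from (2,2-diethoxyethyl)triphenylphosphonium bromide (KHMDS, THF, −78 °C) should give mainly the Z-alkene (2Z,4S,5R)-5-[(tert-butyldimethylsilyl)oxy]-1,1,7,7-tetraethoxyhept-2-en-4-yl benzoate F1. Dihydroxylation (OsO4 cat., NMO, acetone–water) adds syn across the Z-alkene and anti to the allylic benzoate, the usual empirical sense for osmylation next to an allylic oxygen, and should give the all-erythro diol (2R,3S,4S,5R)-5-[(tert-butyldimethylsilyl)oxy]-1,1,7,7-tetraethoxy-2,3-dihydroxyheptan-4-yl benzoate F2. Aqueous TFA followed by Bn2NH (hydrolysis of both acetals, then the same ammonium-salt aldol condensation) should give the enal diol (3S,4S,5S,6R)-5-(benzoyloxy)-6-[(tert-butyldimethylsilyl)oxy]-3,4-dihydroxycyclohex-1-ene-1-carbaldehyde F3. Luche reduction gives the triol (3S,4S,5S,6R)-6-[(tert-butyldimethylsilyl)oxy]-3,4-dihydroxy-1-(hydroxymethyl)cyclohex-1-en-5-yl benzoate F4. BzCl/collidine at −40 °C acylates the primary hydroxyl to [(3S,4S,5S,6R)-5-(benzoyloxy)-6-[(tert-butyldimethylsilyl)oxy]-3,4-dihydroxycyclohex-1-en-1-yl]methyl benzoate F5, and HF·pyridine then gives 13.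

2. Step 2. What may go wrong: loss of ethanol from the transient β,β-dialkoxy aldehyde; benzoate migration to the new hydroxyl at 90 °C; insufficient or inverted enantioselectivity. The fallback is a chiral-pool route that bypasses steps 1 to 3. It sets out from no numbered compound but from commercial 2-deoxy-D-lyxo-hexose (2-deoxy-D-galactose) F6, and comes back at 5. Fischer glycosidation (MeOH, AcCl cat.) gives methyl 2-deoxy-α-D-lyxo-hexopyranoside F7. Selective primary iodination (I2, PPh3, imidazole) gives methyl 2,6-dideoxy-6-iodo-α-D-lyxo-hexopyranoside F8. Silylation of the equatorial 3-hydroxyl (TBSCl, imidazole, DMF) gives methyl 3-O-(tert-butyldimethylsilyl)-2,6-dideoxy-6-iodo-α-D-lyxo-hexopyranoside F9. Benzoylation of the remaining axial 4-hydroxyl (BzCl, pyridine, DMAP) gives methyl 4-O-benzoyl-3-O-(tert-butyldimethylsilyl)-2,6-dideoxy-6-iodo-α-D-lyxo-hexopyranoside F10. Bernet–Vasella fragmentation (Zn dust, THF–H2O, sonication) opens the ring to (3R,4S)-3-[(tert-butyldimethylsilyl)oxy]-1-oxohex-5-en-4-yl benzoate F11. Acetalisation (HC(OEt)3, EtOH, PPTS) gives 5.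

3. Step 7. What may go wrong: over-acylation at the C4 hydroxyl or benzoyl scrambling between neighbouring oxygens. The fallback sets out from 11 and comes back at 12. It replaces acyl transfer by activation of the alcohol: a Mitsunobu esterification (PhCO2H, PPh3, DIAD, THF, 0 °C) forms the oxyphosphonium only at the unhindered primary allylic hydroxyl, and benzoate displaces it at carbon. It makes no new compound, F0.

**Further compounds**

F1 | step 5 | (2Z,4S,5R)-5-[(tert-butyldimethylsilyl)oxy]-1,1,7,7-tetraethoxyhept-2-en-4-yl benzoate | CCOC(OCC)/C=C\[C@H](OC(=O)c1ccccc1)[C@H](O[Si](C)(C)C(C)(C)C)CC(OCC)OCC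
F2 | step 5 | (2R,3S,4S,5R)-5-[(tert-butyldimethylsilyl)oxy]-1,1,7,7-tetraethoxy-2,3-dihydroxyheptan-4-yl benzoate | CCOC(OCC)[C@H](O)[C@H](O)[C@H](OC(=O)c1ccccc1)[C@H](O[Si](C)(C)C(C)(C)C)CC(OCC)OCC
F3 | step 5 | (3S,4S,5S,6R)-5-(benzoyloxy)-6-[(tert-butyldimethylsilyl)oxy]-3,4-dihydroxycyclohex-1-ene-1-carbaldehyde | O=CC1=C[C@H](O)[C@H](O)[C@H](OC(=O)c2ccccc2)[C@@H]1O[Si](C)(C)C(C)(C)C
F4 | step 5 | (3S,4S,5S,6R)-6-[(tert-butyldimethylsilyl)oxy]-3,4-dihydroxy-1-(hydroxymethyl)cyclohex-1-en-5-yl benzoate | OCC1=C[C@H](O)[C@H](O)[C@H](OC(=O)c2ccccc2)[C@@H]1O[Si](C)(C)C(C)(C)C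
F5 | step 5 | [(3S,4S,5S,6R)-5-(benzoyloxy)-6-[(tert-butyldimethylsilyl)oxy]-3,4-dihydroxycyclohex-1-en-1-yl]methyl benzoate | O=C(OCC1=C[C@H](O)[C@H](O)[C@H](OC(=O)c2ccccc2)[C@@H]1O[Si](C)(C)C(C)(C)C)c1ccccc1
F6 | step 2 | 2-deoxy-D-lyxo-hexose (2-deoxy-D-galactose, open-chain form) | O=CC[C@@H](O)[C@@H](O)[C@H](O)CO
F7 | step 2 | methyl 2-deoxy-α-D-lyxo-hexopyranoside | CO[C@@H]1C[C@@H](O)[C@@H](O)[C@@H](CO)O1
F8 | step 2 | methyl 2,6-dideoxy-6-iodo-α-D-lyxo-hexopyranoside | CO[C@@H]1C[C@@H](O)[C@@H](O)[C@@H](CI)O1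
F9 | step 2 | methyl 3-O-(tert-butyldimethylsilyl)-2,6-dideoxy-6-iodo-α-D-lyxo-hexopyranoside | CO[C@@H]1C[C@@H](O[Si](C)(C)C(C)(C)C)[C@@H](O)[C@@H](CI)O1
F10 | step 2 | methyl 4-O-benzoyl-3-O-(tert-butyldimethylsilyl)-2,6-dideoxy-6-iodo-α-D-lyxo-hexopyranoside | CO[C@@H]1C[C@@H](O[Si](C)(C)C(C)(C)C)[C@@H](OC(=O)c2ccccc2)[C@@H](CI)O1
F11 | step 2 | (3R,4S)-3-[(tert-butyldimethylsilyl)oxy]-1-oxohex-5-en-4-yl benzoate | O=CC[C@@H](O[Si](C)(C)C(C)(C)C)[C@@H](OC(=O)c1ccccc1)C=C
F0 | step 7 | none | none
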